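How much target stands in this flask at 3.0 h, and which remedy adds most after that? We keep books on the starting material, and every reading is a percentage of its charge.

| flask | starting material | protic impurity | enzyme | remark | time |
|---|---|---|---|---|---|
| autumn | 0.020 M | 4 mM | 2 µM | the very flask that is asked about, followed so far |  |
| flask | 0.020 M | 4.00 mM | 2.0 µM |  | 3.0 h |

autumn run (percent of the starting material charged)

| time / min | target / % | starting material / % |
|---|---|---|
| 8.00 | 1.0 | 97.2 |
| 20.0 | 2.3 | 92.9 |
| 50.0 | 6.4 | 81.4 |
| 120 | 8.0 | 61.2 |

(scatter of a reading: 0.5 percentage points)

- amber: change nothing and wait 3.0 h more
- blue: at 3.0 h add enzyme, 100% of the amount charged, then wait 3.0 h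
- ochre: at 3.0 h take out 90% of the target then present, then wait 3.0 h
- grey: at 3.0 h add starting material, 50.0% of the amount charged, then wait 3.0 h

* target, in percent of the starting material first charged, at 3.0 h
* the remedy with the largest gain of target, or "none" below 2 percentage points (amber / blue / ochre / grey / none)
* target present, with what was taken out counted in, in percent of the starting material first charged, after blue
* target present, with what was taken out counted in, in percent of the starting material first charged, after ochre

- target that was removed still counts
- additions bring no volume worth counting

At 120 min the autumn run's books show 61.2% still there, 8.0% as target and 30.8% unbooked. The enzyme cannot hold that entry, since its charge is hardly any of the starting material. The protic impurity, taking one mole each, could hold 20.0%, which is less than the unbooked entry, so part of the loss goes elsewhere.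

The fraction left is our clock. Its negative logarithm over time gives 0.00412 /min at 50.0 min and 0.00409 /min at 120 min, so we extend it and expect 47.9% left at 3.0 h. For the target entry we use the keeping share, the target gained per starting material lost between two readings, or in the usual term the differential selectivity. It was 32.4% up to 20.0 min, but between 50.0 min and 120 min it reads 7.92%, a rough value with a scatter of 0.5 percentage points on each reading. Holding that share over the loss still to come, we commit to 9.06% target at 3.0 h.

The forecast says 8%, between 6.8% and 9.2%, so our figure stands higher but inside its range. It picks ochre, with 11.3% after that remedy, and puts blue at 3.5%, reasoning that “if the enzyme drives both steps, more enzyme only speeds the decline”.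

The flask gives 8.76%, and the best remedy is ochre with 15.5%, while blue gives 12.7% against the forecast's 3.5%.

    starting material + target → side product (k = 0.0180 /M/s)
    complex ⇌ enzyme + target (K = 0.0520 M, k = 0.960 /s)
    starting material + protic impurity → quenched substrate (k = 0.00560 /M/s)
    starting material + enzyme ⇌ complex (K = 26.0 /M, k = 1700 /M/s)

The books of this flask close at 3.00 h with 33.3% as side product, each mole of it counted as two of starting material, and 11.5% as quenched substrate. The keeping share of this flask from 1.50 h to 3.00 h is 6.00%. The same flask read at 12 h holds 7.05% target with 6.44% of the starting material left, so its keeping share after 3.00 h is −4.26%.

The readings stem from a simulated flask with made-up constants; scatter was added.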